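A direct plan would assemble the open-chain bromo dienal A1, which carries the 1,10-epoxide, a (2Z,4Z)-dienal at C6 and a Z-2-(bromomethyl)acrylate at C7, and would close the ten-membered ring and the lactone together in one intramolecular zinc allylation that forms C6–C7 and gives the bis-silylated germacranolide A2; the C8 ester would be attached last. Its weakest steps would be: the cross metathesis that would have to join the hindered C8 allylic silyl ether to a 1,1-disubstituted acrylate (slow, homodimers, E/Z mixtures); the alkyne semihydrogenation that would make the (2Z,4Z)-dienal (over-reduction, Z/E drift, oxa-6π closure to a 2H-pyran); and the allylzinc macrocyclisation of A1 to A2, which at high dilution would have to close a strained carbocycle and set C6 and C7 through one chair that only C8 controls.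

The new route makes no C–C macrocyclisation. It exploits C14: as a carboxyl on C10 it ties C10 to O–C3 in a ten-membered glycolate lactone, closed by C–O bond formation. An ester enolate Claisen rearrangement then transposes this lactone into the carbocycle: C1–C10 forms, C2=C3 is created Z inside the ring, and the C3 stereocentre is transferred to C1 and C10. The (E)-2-chlorovinyl terminus delivers C1 as a chloride, so the C10 oxygen later closes the 1,10-epoxide. An O8/O10 acetonide blocks the rival shift through C4=C5. Cross metathesis, the dienal and the allyl-metal ring closure all disappear.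

Key step: step 15

Remark: atoms carry the germacrane numbering of the target (ring C1–C10, lactone carbons C11–C13, hydroxymethyl carbon C14, methyl C15; O3, O6, O8, O10 sit on those carbons). C10 is enolised in step 15, so its configuration in 1–28 serves only to give the cis-dioxane.

Step 1
Reactants: 1 tert-butyl 2-[(4R,6S)-6-(hydroxymethyl)-2,2-dimethyl-1,3-dioxan-4-yl]acetate
Product: 2 tert-butyl 2-[(4R,6S)-6-{[(tert-butyldiphenylsilyl)oxy]methyl}-2,2-dimethyl-1,3-dioxan-4-yl]acetate
Conditions: t-BuPh2SiCl, imidazole, DMF, 0 °C to rt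
Reagents that add atoms: tert-butyldiphenylsilyl chloride, CC(C)(C)[Si](Cl)(c1ccccc1)c1ccccc1
Why: Imidazole-promoted silylation of the only hydroxyl protects the future C14 oxygen until step 12; the commercial dioxane already holds C8 (R) and the O8/O10 acetonide that the key step needs.

Step 2
Reactants: 2 tert-butyl 2-[(4R,6S)-6-{[(tert-butyldiphenylsilyl)oxy]methyl}-2,2-dimethyl-1,3-dioxan-4-yl]acetate
Product: 4 tert-butyl 2-hydroxy-2-[(4R,6S)-6-{[(tert-butyldiphenylsilyl)oxy]methyl}-2,2-dimethyl-1,3-dioxan-4-yl]acetate (both C7 epimers), via potassium enolate 3 (not isolated)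
Conditions: KN(SiMe3)2, THF, −78 °C; 2-(phenylsulfonyl)-3-phenyloxaziridine, −78 °C; aq. NH4Cl
Reagents that add atoms: 2-(phenylsulfonyl)-3-phenyloxaziridine, O=S(=O)(c1ccccc1)N1OC1c1ccccc1
Why: Enolate hydroxylation with an N-sulfonyloxaziridine puts a hydroxyl on C7 at −78 °C, where the β-alkoxy enolate should not eliminate, and prepares a one-carbon degradation; the new carbinol centre is lost in step 3.

Step 3
Reactants: 4 tert-butyl 2-hydroxy-2-[(4R,6S)-6-{[(tert-butyldiphenylsilyl)oxy]methyl}-2,2-dimethyl-1,3-dioxan-4-yl]acetate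
Product: 6 (4R,6S)-6-{[(tert-butyldiphenylsilyl)oxy]methyl}-2,2-dimethyl-1,3-dioxane-4-carbaldehyde, via 1,2-diol 5 (not isolated)
Conditions: LiAlH4, THF, 0 °C; then NaIO4, THF–pH 7 buffer, 0 °C
Reagents that add atoms: none
Why: Hydride reduction of the α-hydroxy ester to the 1,2-diol and periodate glycol cleavage should excise the ester carbon and leave the α-alkoxy aldehyde at C7 with C8 untouched.

Step 4
Reactants: 6 (4R,6S)-6-{[(tert-butyldiphenylsilyl)oxy]methyl}-2,2-dimethyl-1,3-dioxane-4-carbaldehyde; 7 methyl acrylate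
Product: 8 methyl 2-{hydroxy[(4R,6S)-6-{[(tert-butyldiphenylsilyl)oxy]methyl}-2,2-dimethyl-1,3-dioxan-4-yl]methyl}prop-2-enoate (both carbinol epimers)
Conditions: DABCO (1 equiv), MeOH, rt
Reagents that add atoms: none
Why: The Morita–Baylis–Hillman reaction of the α-alkoxy aldehyde installs C11, C12 and C13; either carbinol epimer serves, because C7 becomes sp2 in step 5.

Step 5
Reactants: 8 methyl 2-{hydroxy[(4R,6S)-6-{[(tert-butyldiphenylsilyl)oxy]methyl}-2,2-dimethyl-1,3-dioxan-4-yl]methyl}prop-2-enoate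
Product: 9 methyl (2Z)-2-(bromomethyl)-3-[(4R,6S)-6-{[(tert-butyldiphenylsilyl)oxy]methyl}-2,2-dimethyl-1,3-dioxan-4-yl]prop-2-enoate
Conditions: NBS, Me2S, CH2Cl2, −30 to 0 °C
Reagents that add atoms: N-bromosuccinimide, O=C1CCC(=O)N1Br
Why: The bromodimethylsulfonium reagent substitutes the allylic alcohol with transposition (SN2') and should give the conjugated (Z)-2-(bromomethyl)enoate under neutral conditions that spare the acetonide and the silyl ether.

Step 6
Reactants: 10 but-2-yn-1-ol
Product: 12 (Z)-3-iodobut-2-en-1-ol, via cyclic alkenylalanate 11 (not isolated)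
Conditions: NaAlH2(OCH2CH2OMe)2, THF, 0 °C to rt; then I2, −78 to 0 °C
Reagents that add atoms: iodine, [I][I]
Why: Hydroxyl-directed trans-hydroalumination places aluminium on the distal carbon in a five-membered alanate and iodinolysis goes with retention, so only the Z-iodide (future C4) should form.

Step 7
Reactants: 12 (Z)-3-iodobut-2-en-1-ol
Product: 13 (Z)-3-iodobut-2-enal
Conditions: MnO2, CH2Cl2, rt, dark
Reagents that add atoms: none
Why: Allylic oxidation on MnO2 is neutral and keeps the Z geometry when run briefly in the dark.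

Step 8
Reactants: 9 methyl (2Z)-2-(bromomethyl)-3-[(4R,6S)-6-{[(tert-butyldiphenylsilyl)oxy]methyl}-2,2-dimethyl-1,3-dioxan-4-yl]prop-2-enoate; 13 (Z)-3-iodobut-2-enal
Product: 16 4,5-cis-3-methylene-5-[(Z)-2-iodoprop-1-en-1-yl]-4-[(4R,6S)-6-{[(tert-butyldiphenylsilyl)oxy]methyl}-2,2-dimethyl-1,3-dioxan-4-yl]dihydrofuran-2(3H)-one (C6 and C7 as in the target), via Z-allylzinc bromide 14 (not isolated), via bromozinc alkoxide 15 (not isolated)
Conditions: activated Zn dust, THF–sat. aq. NH4Cl, 0 °C to rt
Reagents that add atoms: none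
Why: In this intermolecular Barbier-type 2-(alkoxycarbonyl)allylation zinc inserts only into the allylic bromide, the Z-allylzinc adds through its γ-carbon C7 in a closed chair (C8 axial, hence the 6,7-syn pair), the face is set by C8 (H8 eclipsing the alkene, the ring bond C8–C9 anti to the forming bond, the C8–O bond outward), and the zinc alkoxide closes the cis-lactone.

Step 9
Reactants: 16 cis-lactone
Product: 18 methyl acetal of the lactol (2-methoxy-3-methylenetetrahydrofuran ring; both anomers), via lactol 17 (not isolated)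
Conditions: i-Bu2AlH (1.1 equiv), CH2Cl2, −78 °C; potassium sodium tartrate work-up; then Ag2O, MeI, MeCN, rt
Reagents that add atoms: methyl iodide, CI
Why: Half-reduction of the lactone and neutral O-methylation of the lactol mask the α-methylene lactone (a Michael acceptor that the amide base of step 15 would not tolerate) as a mixed acetal; C6 and C7 are untouched and the anomeric centre is removed again when the lactone is restored in steps 16 and 17.

Step 10
Reactants: 18 alkenyl iodide acetal; 19 3-(trimethylsilyl)prop-2-ynal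
Product: 21 (3R)-propargylic alcohol (18 with iodine replaced by (R)-CH(OH)–C≡CH), via C-silylated propargylic alcohol 20 (not isolated)
Conditions: CrCl2, NiCl2 (cat.), N-[2-(4-isopropyl-4,5-dihydrooxazol-2-yl)-6-methylphenyl]methanesulfonamide (the enantiomer that gives 3R), Et3N, THF, rt; then K2CO3, MeOH, 0 °C
Reagents that add atoms: none
Why: In this Nozaki–Hiyama–Kishi coupling the alkenyl iodide reacts with retention of the Z geometry (C3 cis to C6) and the chiral sulfonamide ligand on chromium should set the new C3 carbinol as R by reagent control; carbonate in methanol then cleaves only the C(sp)–Si bond.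

Step 11
Reactants: 21 (3R)-propargylic alcohol
Product: 23 (1E,3R)-chloroalkenyl carbinol (21 with C≡CH converted to (E)-CH=CHCl), via E-alkenylzirconocene chloride 22 (not isolated)
Conditions: Cp2Zr(H)Cl (2.5 equiv), THF, rt; then N-chlorosuccinimide, 0 °C
Reagents that add atoms: N-chlorosuccinimide, O=C1CCC(=O)N1Cl
Why: Hydrozirconation of the terminal alkyne (syn, zirconium on C1, far faster than on the 1,1-disubstituted and trisubstituted alkenes) and chlorination of the C–Zr bond with retention should give only the E-chloroalkene, the terminus that the key step needs.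

Step 12
Reactants: 23 (1E,3R)-chloroalkenyl carbinol
Product: 24 primary alcohol (23 without the silyl group; C14 is CH2OH)
Conditions: Bu4NF, THF, 0 °C to rt
Reagents that add atoms: none
Why: Fluoride cleaves the silicon–oxygen bond of the primary silyl ether; the acetals, the vinyl chloride and the carbinol are inert.

Step 13
Reactants: 24 primary alcohol
Product: 26 seco acid (C14 carboxylic acid with free C3 hydroxyl), via aldehyde 25 (not isolated)
Conditions: TEMPO (cat.), PhI(OAc)2, CH2Cl2, 0 °C; then NaClO2, NaH2PO4, 2-methylbut-2-ene, t-BuOH–H2O, 0 °C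
Reagents that add atoms: sodium chlorite, [Na+].[O-]Cl=O
Why: Oxoammonium oxidation should take the unhindered primary alcohol in preference to the hindered secondary C3 hydroxyl, and the chlorite (Pinnick) oxidation turns the aldehyde into the acid without touching the alkenes.

Step 14
Reactants: 26 seco acid
Product: 28 ten-membered lactone (ester C14–O3; ring atoms O3, C14, C10, C9, C8, C7, C6, C5, C4, C3; 3R, 4Z; O8/O10 acetonide; exocyclic (E)-2-chlorovinyl group on C3), via mixed anhydride 27 (not isolated)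
Conditions: 2-methyl-6-nitrobenzoic anhydride, DMAP, Et3N, CH2Cl2, rt, slow addition (final 1 mM)
Reagents that add atoms: none
Why: The Shiina macrolactonisation closes the ring by C–O bond formation under mild basic conditions; the cis-dioxane, the fused five-membered acetal and the Z alkene hold C14 and O3 close, and the bis-allylic C3–O bond is not ionised.

Step 15
Reactants: 28 ten-membered lactone
Product: 32 methyl ester of the ten-membered carbocycle (C1 chloride; 2Z,4Z-diene; C10 bearing CO2Me and the acetonide oxygen O10), via silyl ketene acetal 29 (not isolated), via trimethylsilyl ester 30 (not isolated), via carboxylic acid 31 (not isolated)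
Conditions: LiN(SiMe3)2, Me3SiCl–Et3N (premixed), THF, −78 °C; warm to rt, then 50 °C; 5% citric acid; then Me3SiCHN2, MeOH–toluene, 0 °C
Reagents that add atoms: trimethylsilyldiazomethane, C[Si](C)(C)C=[N+]=[N-]
Why: LiN(SiMe3)2 removes H10 and Me3SiCl traps the enolate as silyl ketene acetal 29, whose geometry is fixed twice (the lactone ring holds O3 cis to C9, lithium chelation holds the enolate oxygen cis to O10), and on warming the O3–C14=C10 unit and the allylic ester O3–C3–C2=C1 undergo a [3,3] shift that forms C10–C1, breaks C3–O3 and releases C14 as the silyl ester. The closest known reaction type is the Ireland–Claisen rearrangement of lactone silyl ketene acetals that carry an alkenyl group on the carbinol carbon, which turns an n-membered lactone into an n-membered cycloalkene carboxylic acid. The ten-membered carbocycle is closed by this ring transposition without high dilution, and because C9 and C4, the two ends of the tether, sit on the same open side of a boat-shaped six-atom array, the new C2=C3 bond should be Z, which completes the 2Z,4Z-diene. In that boat the 3R centre is transferred suprafacially: C10 takes C1 on the face cis to C7 (target configuration, O10 retained), and the E chlorine points outward, so that C1 carries Cl placed for the later anti displacement by O10 (inversion at C1) that gives the cis 1R,10R-epoxide. The selectivity needed is for the exocyclic chlorovinyl group over the ring alkene C4=C5 (a four-atom ring contraction to a cyclohexane), and the O8/O10 acetonide secures it, because a C10–C5 bond would create a 2,4-dioxabicyclo[3.3.1]nonane with C7 and the new bond diaxial against an endo acetonide methyl, whereas the path to C1 keeps C7 equatorial.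

Step 16
Reactants: 32 methyl ester of the carbocycle
Product: 34 chlorohydrin triol lactol (C1 Cl; C8, C10 and C14 hydroxyls; C12 lactol; both anomers), via primary alcohol 33 (not isolated)
Conditions: i-Bu2AlH (2.5 equiv), CH2Cl2, −78 to −40 °C; potassium sodium tartrate work-up; then AcOH–THF–H2O (3:1:1), 40 °C
Reagents that add atoms: water, O
Why: Hydride reduction of the hindered ester gives the C14 alcohol without attacking the allylic chloride, and mild aqueous acid then removes the acetonide and hydrolyses the methyl acetal, while the chloride next to the oxygenated quaternary C10 should resist ionisation and, with no base present, the chlorohydrin does not yet close.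

Step 17
Reactants: 34 chlorohydrin triol lactol
Product: 35 chlorohydrin triol lactone (1-chloro-8,10,14-trihydroxygermacra-2Z,4Z,11(13)-trien-12,6-olide, cis-fused)
Conditions: MnO2, CH2Cl2, rt
Reagents that add atoms: none
Why: MnO2 oxidises only the allylic lactol, to the α-methylene-γ-lactone, and leaves the non-allylic primary, secondary and tertiary hydroxyls.

Step 18
Reactants: 35 chlorohydrin triol lactone
Product: 36 14-O-triethylsilyl ether of 35
Conditions: Et3SiCl (1.05 equiv), imidazole, CH2Cl2, −40 °C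
Reagents that add atoms: triethylsilyl chloride, CC[Si](Cl)(CC)CC
Why: At low temperature the silyl chloride should react with the primary C14 hydroxyl far faster than with the secondary C8 hydroxyl, and the tertiary C10 hydroxyl is inert.

Step 19
Reactants: 37 (E)-but-2-enal
Product: 38 (Z)-2-iodobut-2-enal
Conditions: I2, K2CO3, DMAP (cat.), THF–H2O, rt
Reagents that add atoms: iodine, [I][I]
Why: Baylis–Hillman-type α-iodination (conjugate addition of DMAP, iodination, elimination) replaces only the α-hydrogen, so methyl and iodine end up cis.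

Step 20
Reactants: 38 (Z)-2-iodobut-2-enal
Product: 39 (Z)-2-iodobut-2-en-1-ol
Conditions: NaBH4, MeOH, −20 °C
Reagents that add atoms: none
Why: Borohydride 1,2-reduction of the enal leaves the alkenyl iodide and its geometry untouched.

Step 21
Reactants: 39 (Z)-2-iodobut-2-en-1-ol
Product: 40 tert-butyl{[(Z)-2-iodobut-2-en-1-yl]oxy}dimethylsilane
Conditions: t-BuMe2SiCl, imidazole, CH2Cl2, rt
Reagents that add atoms: tert-butyldimethylsilyl chloride, CC(C)(C)[Si](C)(C)Cl
Why: This is a standard silyl protection of a primary alcohol.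

Step 22
Reactants: 40 tert-butyl{[(Z)-2-iodobut-2-en-1-yl]oxy}dimethylsilane
Product: 42 (Z)-2-{[(tert-butyldimethylsilyl)oxy]methyl}but-2-enoic acid, via alkenyllithium 41 (not isolated)
Conditions: t-BuLi (2.1 equiv), Et2O, −78 °C; CO2; cold 1 M HCl
Reagents that add atoms: carbon dioxide, O=C=O
Why: Iodine–lithium exchange at −78 °C gives a configurationally stable alkenyllithium that is carboxylated with retention, which fixes the Z geometry of the side chain.

Step 23
Reactants: 36 14-O-triethylsilyl chlorohydrin lactone; 42 (Z)-2-{[(tert-butyldimethylsilyl)oxy]methyl}but-2-enoic acid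
Product: 44 8-O-acyl chlorohydrin (36 esterified at O8 with the silylated side chain), via mixed anhydride 43 (not isolated)
Conditions: 42, 2,4,6-Cl3C6H2COCl, Et3N, toluene, rt; then 36, DMAP (0.5 equiv), 0 °C to rt
Reagents that add atoms: none
Why: Yamaguchi esterification acylates the secondary C8 hydroxyl (retention at C8), the tertiary C10 hydroxyl is not acylated, and the low DMAP loading limits Z to E isomerisation of the acid.

Step 24
Reactants: 44 8-O-acyl chlorohydrin
Product: 45 14-O-triethylsilyl, side-chain O-tert-butyldimethylsilyl ether of the target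
Conditions: Cs2CO3, MeCN, 0 °C to rt
Reagents that add atoms: none
Why: In this intramolecular Williamson reaction the C10 alkoxide displaces the anti-disposed allylic chloride at C1 with inversion, which should give the cis 1R,10R-epoxide; no other free hydroxyl is present.

Step 25
Reactants: 45 bis-silyl ether of the target
Product: 46 target CNP0165856.1
Conditions: Et3N·3HF, MeCN, rt
Reagents that add atoms: none
Why: This nearly neutral fluoride source removes both primary silyl groups without opening the vinyl epoxide, adding to the methylene lactone or moving the ester.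

Compound list

1 | tert-butyl 2-[(4R,6S)-6-(hydroxymethyl)-2,2-dimethyl-1,3-dioxan-4-yl]acetate | CC(C)(C)OC(=O)C[C@H]1C[C@@H](CO)OC(C)(C)O1 | starting material
2 | tert-butyl 2-[(4R,6S)-6-{[(tert-butyldiphenylsilyl)oxy]methyl}-2,2-dimethyl-1,3-dioxan-4-yl]acetate | CC(C)(C)OC(=O)C[C@H]1C[C@@H](CO[Si](c2ccccc2)(c2ccccc2)C(C)(C)C)OC(C)(C)O1 | intermediate
3 | potassium enolate of 2 | CC(C)(C)OC([O-])=C[C@H]1C[C@@H](CO[Si](c2ccccc2)(c2ccccc2)C(C)(C)C)OC(C)(C)O1.[K+] | intermediate
4 | tert-butyl 2-hydroxy-2-[(4R,6S)-6-{[(tert-butyldiphenylsilyl)oxy]methyl}-2,2-dimethyl-1,3-dioxan-4-yl]acetate (both C7 epimers) | CC(C)(C)OC(=O)C(O)[C@H]1C[C@@H](CO[Si](c2ccccc2)(c2ccccc2)C(C)(C)C)OC(C)(C)O1 | intermediate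
5 | 1-[(4R,6S)-6-{[(tert-butyldiphenylsilyl)oxy]methyl}-2,2-dimethyl-1,3-dioxan-4-yl]ethane-1,2-diol | OCC(O)[C@H]1C[C@@H](CO[Si](c2ccccc2)(c2ccccc2)C(C)(C)C)OC(C)(C)O1 | intermediate
6 | (4R,6S)-6-{[(tert-butyldiphenylsilyl)oxy]methyl}-2,2-dimethyl-1,3-dioxane-4-carbaldehyde (C7 aldehyde) | O=C[C@H]1C[C@@H](CO[Si](c2ccccc2)(c2ccccc2)C(C)(C)C)OC(C)(C)O1 | intermediate
7 | methyl acrylate | C=CC(=O)OC | starting material
8 | methyl 2-{hydroxy[(4R,6S)-6-{[(tert-butyldiphenylsilyl)oxy]methyl}-2,2-dimethyl-1,3-dioxan-4-yl]methyl}prop-2-enoate (both carbinol epimers) | C=C(C(=O)OC)C(O)[C@H]1C[C@@H](CO[Si](c2ccccc2)(c2ccccc2)C(C)(C)C)OC(C)(C)O1 | intermediate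
9 | methyl (2Z)-2-(bromomethyl)-3-[(4R,6S)-6-{[(tert-butyldiphenylsilyl)oxy]methyl}-2,2-dimethyl-1,3-dioxan-4-yl]prop-2-enoate | COC(=O)/C(CBr)=C/[C@H]1C[C@@H](CO[Si](c2ccccc2)(c2ccccc2)C(C)(C)C)OC(C)(C)O1 | intermediate
10 | but-2-yn-1-ol | CC#CCO | starting material
11 | cyclic sodium alkenylalanate (five-membered O–Al–C ring, two 2-methoxyethoxy ligands) | CC1=CCO[Al-]1(OCCOC)OCCOC.[Na+] | intermediate
12 | (Z)-3-iodobut-2-en-1-ol | OC/C=C(\I)C | intermediate
13 | (Z)-3-iodobut-2-enal | O=C/C=C(\I)C | intermediate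
14 | (Z)-2-(methoxycarbonyl)allylzinc bromide from 9 | COC(=O)/C(C[Zn]Br)=C/[C@H]1C[C@@H](CO[Si](c2ccccc2)(c2ccccc2)C(C)(C)C)OC(C)(C)O1 | intermediate
15 | bromozinc alkoxide of the open adduct (C6–C7 bond formed, O6–Zn, C7 bearing the methyl acrylate unit) | C=C(C(=O)OC)[C@@H]([C@@H](O[Zn]Br)/C=C(C)\I)[C@H]1C[C@@H](CO[Si](c2ccccc2)(c2ccccc2)C(C)(C)C)OC(C)(C)O1 | intermediate
16 | 4,5-cis-3-methylene-5-[(Z)-2-iodoprop-1-en-1-yl]-4-[(4R,6S)-6-{[(tert-butyldiphenylsilyl)oxy]methyl}-2,2-dimethyl-1,3-dioxan-4-yl]dihydrofuran-2(3H)-one (C6, C7 as in the target) | I/C(C)=C\[C@@H]1OC(=O)C(=C)[C@@H]1[C@H]1C[C@@H](CO[Si](c2ccccc2)(c2ccccc2)C(C)(C)C)OC(C)(C)O1 | intermediate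
17 | lactol from 16 (2-hydroxy-3-methylenetetrahydrofuran ring, both anomers) | I/C(C)=C\[C@@H]1OC(O)C(=C)[C@@H]1[C@H]1C[C@@H](CO[Si](c2ccccc2)(c2ccccc2)C(C)(C)C)OC(C)(C)O1 | intermediate
18 | methyl acetal of 17 (2-methoxy-3-methylenetetrahydrofuran ring, both anomers) | I/C(C)=C\[C@@H]1OC(OC)C(=C)[C@@H]1[C@H]1C[C@@H](CO[Si](c2ccccc2)(c2ccccc2)C(C)(C)C)OC(C)(C)O1 | intermediate
19 | 3-(trimethylsilyl)prop-2-ynal | C[Si](C)(C)C#CC=O | starting material
20 | C-silylated propargylic alcohol (18 with iodine replaced by CH(OH)–C≡C–SiMe3, C3 as in 21) | C[Si](C)(C)C#C[C@@H](O)/C(C)=C\[C@@H]1OC(OC)C(=C)[C@@H]1[C@H]1C[C@@H](CO[Si](c2ccccc2)(c2ccccc2)C(C)(C)C)OC(C)(C)O1 | intermediate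
21 | (3R)-propargylic alcohol (18 with iodine replaced by (R)-CH(OH)–C≡CH; C4=C5 Z) | C#C[C@@H](O)/C(C)=C\[C@@H]1OC(OC)C(=C)[C@@H]1[C@H]1C[C@@H](CO[Si](c2ccccc2)(c2ccccc2)C(C)(C)C)OC(C)(C)O1 | intermediate
22 | (E)-alkenylzirconocene chloride from 21 (zirconium on C1, O3 as zirconium alkoxide) | Cl[Zr](C1C=CC=C1)(C1C=CC=C1)/C=C/[C@@H](O[Zr](Cl)(C1C=CC=C1)C1C=CC=C1)/C(C)=C\[C@@H]1OC(OC)C(=C)[C@@H]1[C@H]1C[C@@H](CO[Si](c2ccccc2)(c2ccccc2)C(C)(C)C)OC(C)(C)O1 | intermediate
23 | (1E,3R)-chloroalkenyl carbinol (21 with C≡CH converted to (E)-CH=CHCl) | Cl/C=C/[C@@H](O)/C(C)=C\[C@@H]1OC(OC)C(=C)[C@@H]1[C@H]1C[C@@H](CO[Si](c2ccccc2)(c2ccccc2)C(C)(C)C)OC(C)(C)O1 | intermediate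
24 | primary alcohol (23 without the silyl group, C14 CH2OH) | Cl/C=C/[C@@H](O)/C(C)=C\[C@@H]1OC(OC)C(=C)[C@@H]1[C@H]1C[C@@H](CO)OC(C)(C)O1 | intermediate
25 | C14 aldehyde of 24 | Cl/C=C/[C@@H](O)/C(C)=C\[C@@H]1OC(OC)C(=C)[C@@H]1[C@H]1C[C@@H](C=O)OC(C)(C)O1 | intermediate
26 | seco acid (C14 carboxylic acid, free C3 hydroxyl) | Cl/C=C/[C@@H](O)/C(C)=C\[C@@H]1OC(OC)C(=C)[C@@H]1[C@H]1C[C@@H](C(=O)O)OC(C)(C)O1 | intermediate
27 | mixed anhydride of 26 and 2-methyl-6-nitrobenzoic acid | Cl/C=C/[C@@H](O)/C(C)=C\[C@@H]1OC(OC)C(=C)[C@@H]1[C@H]1C[C@@H](C(=O)OC(=O)c2c(C)cccc2[N+](=O)[O-])OC(C)(C)O1 | intermediate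
28 | ten-membered lactone (ester C14–O3; 3R, 4Z; O8/O10 acetonide; cis-fused methyl acetal ring at C6/C7; (E)-2-chlorovinyl on C3) | O=C1O[C@H](/C=C/Cl)/C(C)=C\[C@@H]2OC(OC)C(=C)[C@@H]2[C@H]3C[C@@H]1OC(C)(C)O3 | intermediate
29 | trimethylsilyl ketene acetal of 28 (C14=C10, O3 cis to C9) | C[Si](C)(C)O/C1=C2\OC(C)(C)O[C@H](C2)[C@H]3C(=C)C(OC)O[C@H]3/C=C(C)\[C@@H](/C=C/Cl)O1 | intermediate
30 | trimethylsilyl ester of 31 | C[Si](C)(C)OC(=O)[C@@]12C[C@@H](OC(C)(C)O1)[C@H]1C(=C)C(OC)O[C@H]1/C=C(C)\C=C/[C@@H]2Cl | intermediate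
31 | carboxylic acid of the ten-membered carbocycle (C1 Cl; 2Z,4Z; C10 bearing CO2H and acetonide O10) | OC(=O)[C@@]12C[C@@H](OC(C)(C)O1)[C@H]1C(=C)C(OC)O[C@H]1/C=C(C)\C=C/[C@@H]2Cl | intermediate
32 | methyl ester of 31 | COC(=O)[C@@]12C[C@@H](OC(C)(C)O1)[C@H]1C(=C)C(OC)O[C@H]1/C=C(C)\C=C/[C@@H]2Cl | intermediate
33 | C14 primary alcohol from 32 | OC[C@@]12C[C@@H](OC(C)(C)O1)[C@H]1C(=C)C(OC)O[C@H]1/C=C(C)\C=C/[C@@H]2Cl | intermediate
34 | chlorohydrin triol lactol (C1 Cl; C8, C10, C14 hydroxyls; C12 lactol, both anomers) | OC[C@]1(O)C[C@@H](O)[C@H]2C(=C)C(O)O[C@H]2/C=C(C)\C=C/[C@@H]1Cl | intermediate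
35 | 1-chloro-8,10,14-trihydroxygermacra-2Z,4Z,11(13)-trien-12,6-olide (cis-lactone) | OC[C@]1(O)C[C@@H](O)[C@H]2C(=C)C(=O)O[C@H]2/C=C(C)\C=C/[C@@H]1Cl | intermediate
36 | 14-O-triethylsilyl ether of 35 | CC[Si](CC)(CC)OC[C@]1(O)C[C@@H](O)[C@H]2C(=C)C(=O)O[C@H]2/C=C(C)\C=C/[C@@H]1Cl | intermediate
37 | (E)-but-2-enal | C/C=C/C=O | starting material
38 | (Z)-2-iodobut-2-enal | C/C=C(\I)C=O | intermediate
39 | (Z)-2-iodobut-2-en-1-ol | C/C=C(\I)CO | intermediate
40 | tert-butyl{[(Z)-2-iodobut-2-en-1-yl]oxy}dimethylsilane | C/C=C(\I)CO[Si](C)(C)C(C)(C)C | intermediate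
41 | alkenyllithium from 40 (lithium cis to methyl) | C/C=C(\[Li])CO[Si](C)(C)C(C)(C)C | intermediate
42 | (Z)-2-{[(tert-butyldimethylsilyl)oxy]methyl}but-2-enoic acid | C/C=C(\C(=O)O)CO[Si](C)(C)C(C)(C)C | intermediate
43 | mixed anhydride of 42 and 2,4,6-trichlorobenzoic acid | C/C=C(\C(=O)OC(=O)c1c(Cl)cc(Cl)cc1Cl)CO[Si](C)(C)C(C)(C)C | intermediate
44 | 8-O-acyl chlorohydrin (36 esterified at O8 with the silylated side chain) | CC[Si](CC)(CC)OC[C@]1(O)C[C@@H](OC(=O)/C(=C\C)CO[Si](C)(C)C(C)(C)C)[C@H]2C(=C)C(=O)O[C@H]2/C=C(C)\C=C/[C@@H]1Cl | intermediate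
45 | 14-O-triethylsilyl, side-chain O-tert-butyldimethylsilyl ether of the target | CC[Si](CC)(CC)OC[C@]12C[C@@H](OC(=O)/C(=C\C)CO[Si](C)(C)C(C)(C)C)[C@H]3C(=C)C(=O)O[C@H]3/C=C(C)\C=C/[C@H]1O2 | intermediate
46 | CNP0165856.1, (1R,6S,7R,8R,10R)-1,10-epoxy-14-hydroxy-8-[(Z)-2-(hydroxymethyl)but-2-enoyloxy]germacra-2Z,4Z,11(13)-trien-12,6-olide | C=C1C(=O)O[C@H]2/C=C(C)\C=C/[C@H]3O[C@@]3(CO)C[C@@H](OC(=O)/C(=C\C)CO)[C@@H]12 | target

Total step count: 25. Longest linear sequence: 19 steps (steps 1–5, 8–18 and 23–25).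

The three steps most likely to fail:

Step 15. The [3,3] shift may run through the ring alkene C4=C5 instead of the chlorovinyl group (ring contraction), or through a chair-like array that gives the E alkene and the wrong C1 epimer. The fallback sets out from 28 and masks the ring alkene. Epoxidation with 3-chloroperbenzoic acid and NaHCO3 at the most electron-rich, trisubstituted C4=C5 bond would give the 4,5-epoxy lactone F2 (either cis-epoxide serves). F2 has only one allylic terminus left and would be rearranged as in step 15 to the 4,5-epoxy methyl ester F3. Stereospecific deoxygenation of F3 with CH3ReO3 (cat.) and PPh3, which retains the alkene geometry, would return to the route at 32.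

Step 14. The ring closure may give oligomers, or the hindered bis-allylic C3 hydroxyl may fail to accept the activated acyl group. The fallback sets out from 18 and activates the alcohol instead of the acid. Step 10 would be run with the enantiomeric ligand to give the 3-epimeric propargylic alcohol F4, and steps 11–13 would carry it to the 3-epimeric chloroalkenyl carbinol F5, the 3-epimeric primary alcohol F6 and the 3-epimeric seco acid F7. A Mitsunobu lactonisation of F7 (PPh3, diisopropyl azodicarboxylate, toluene, high dilution), in which the carboxylate displaces the activated C3 oxygen with inversion, would rejoin the route at 28.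

Step 8. Facial selectivity under the control of C8 may be poor, and 1,3-metal shifts may erode the Z geometry of the allylzinc, so that lactone diastereomers form. The fallback sets out from 9 and replaces substrate control by a configurationally stable reagent under catalyst control. Borylation with B2pin2 and Pd2(dba)3 would give the (Z)-allylboronate F1. Allylboration of 13 with F1 under a chiral phosphoric acid catalyst (closed chair, Z reagent giving the syn pair), followed by acid-induced lactonisation, would return to the route at 16.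

Further compounds

F1 | step 8 | methyl (2E)-3-[(4R,6S)-6-{[(tert-butyldiphenylsilyl)oxy]methyl}-2,2-dimethyl-1,3-dioxan-4-yl]-2-[(4,4,5,5-tetramethyl-1,3,2-dioxaborolan-2-yl)methyl]prop-2-enoate | COC(=O)/C(CB1OC(C)(C)C(C)(C)O1)=C/[C@H]1C[C@@H](CO[Si](c2ccccc2)(c2ccccc2)C(C)(C)C)OC(C)(C)O1
F2 | step 15 | 4,5-epoxide of lactone 28 (cis-epoxide, one of two faces) | O=C1O[C@H](/C=C/Cl)[C@]2(C)O[C@@H]2[C@@H]2OC(OC)C(=C)[C@@H]2[C@H]3C[C@@H]1OC(C)(C)O3
F3 | step 15 | 4,5-epoxide of methyl ester 32 (2Z) | COC(=O)[C@@]12C[C@@H](OC(C)(C)O1)[C@H]1C(=C)C(OC)O[C@H]1[C@H]1O[C@@]1(C)/C=C\[C@@H]2Cl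
F4 | step 14 | 3-epimer of propargylic alcohol 21 | C#C[C@H](O)/C(C)=C\[C@@H]1OC(OC)C(=C)[C@@H]1[C@H]1C[C@@H](CO[Si](c2ccccc2)(c2ccccc2)C(C)(C)C)OC(C)(C)O1
F5 | step 14 | 3-epimer of chloroalkenyl carbinol 23 | Cl/C=C/[C@H](O)/C(C)=C\[C@@H]1OC(OC)C(=C)[C@@H]1[C@H]1C[C@@H](CO[Si](c2ccccc2)(c2ccccc2)C(C)(C)C)OC(C)(C)O1
F6 | step 14 | 3-epimer of primary alcohol 24 | Cl/C=C/[C@H](O)/C(C)=C\[C@@H]1OC(OC)C(=C)[C@@H]1[C@H]1C[C@@H](CO)OC(C)(C)O1
F7 | step 14 | 3-epimer of seco acid 26 | Cl/C=C/[C@H](O)/C(C)=C\[C@@H]1OC(OC)C(=C)[C@@H]1[C@H]1C[C@@H](C(=O)O)OC(C)(C)O1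
A1 | direct plan | methyl (2Z,4R)-2-(bromomethyl)-5-{(2R,3R)-2-[(tert-butyldimethylsilyloxy)methyl]-3-[(1Z,3Z)-3-methyl-5-oxopenta-1,3-dien-1-yl]oxiran-2-yl}-4-(triethylsilyloxy)pent-2-enoate | O=C/C=C(C)\C=C/[C@H]1O[C@@]1(CO[Si](C)(C)C(C)(C)C)C[C@@H](O[Si](CC)(CC)CC)/C=C(\CBr)C(=O)OC
A2 | direct plan | 14-(tert-butyldimethylsilyloxy)-1,10-epoxy-8-(triethylsilyloxy)germacra-2Z,4Z,11(13)-trien-12,6-olide | C=C1C(=O)O[C@H]2/C=C(C)\C=C/[C@H]3O[C@@]3(CO[Si](C)(C)C(C)(C)C)C[C@@H](O[Si](CC)(CC)CC)[C@@H]12
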